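3 questions stand: two orders round the violet charge and one share in the grey flask. One ledger serves them.

| flask | Sbt | Ptn | time |
|---|---|---|---|
| violet | 0.300 M | 0.300 M |  |
| blue | 0.180 M | 0.180 M |  |
| red | 0.300 M | 0.450 M |  |
| amber | 0.600 M | 0.300 M |  |
| grey | 0.900 M | 0.900 M | 7.1 min |

| run | time / min | [Pdt] / M |
|---|---|---|
| violet run | 1.2 | 0.0481 |
| violet run | 2.4 | 0.0702 |
| violet run | 3.5 | 0.0824 |
| violet run | 4.7 | 0.0911 |
| violet run | 5.9 | 0.0969 |
| violet run | 7.1 | 0.0991 |
| blue run | 1.2 | 0.0120 |
| blue run | 2.4 | 0.0212 |
| blue run | 3.5 | 0.0263 |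
| blue run | 4.7 | 0.0316 |
| blue run | 5.9 | 0.0353 |
| blue run | 7.1 | 0.0355 |
| red run | 1.2 | 0.0916 |
| red run | 2.4 | 0.1272 |
| red run | 3.5 | 0.1427 |
| red run | 4.7 | 0.1518 |
| red run | 5.9 | 0.1573 |
| red run | 7.1 | 0.1586 |
| amber run | 1.2 | 0.0774 |
| amber run | 2.4 | 0.1035 |
| amber run | 3.5 | 0.1157 |
| amber run | 4.7 | 0.1242 |
| amber run | 5.9 | 0.1279 |
| amber run | 7.1 | 0.1290 |

(readings scatter by 9 × 10⁻⁴ M)

1. how the opening rate goes with [Ptn] round the charge of the violet run: the exponent of the rate at two percent of Sbt gone to Pdt
2. how the opening rate goes with [Sbt] round the charge of the violet run: the exponent of the rate at two percent of Sbt gone to Pdt (one fixed amount of Pdt, the same in the runs compared)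
3. Pdt in the grey run at 7.1 min, as a share of the Sbt charged

- Overall: Sbt + Ptn -> Pdt.
- Constant volume, constant temperature.
- "The second partner" is Ptn.
- An order is taken over about fifteen percent of the charge, up and down.

Keep the books on Sbt, the limiting reagent in the red run and level with Ptn in the violet and grey charges. Follow one Sbt molecule to 7.1 min. In the violet run, 33.0% of the charge is read as Pdt and 67.0% is not. The last interval adds 0.733% of the charge.

Now write that fork as one figure. The violet run stands at 0.493: these are the Pdt odds, the share of the Sbt charge read as Pdt over the share not so read, at the last reading. The red run, with more Ptn on the same Sbt, reads 1.12, an exponent of 2.03 in the Ptn charge. The amber run, with more Sbt on the same Ptn, reads 0.274, an exponent of −0.849 in the Sbt charge.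

Round these to a rule for the one time 7.1 min: the odds go with the Ptn charge squared over the Sbt charge. Take the other branch of the fork as free of Ptn, and commit to an opening order near 2 in Ptn. Guess 1 in Sbt, with the other branch one order higher. For the grey run, the rule scales the violet odds by 3.00, which gives 1.48, or 59.7% of the charge. Check the rule on the blue run: it reads 0.246 against a rule value of 0.296. Hold the grey figure loosely.

The forecast differs. It gives 1.7 in Ptn, 0.8 in Sbt and 55% for the grey run, which is less than my 59.7%. Of the flattening curves it says “the reaction is being choked by product or by a dying catalyst”.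

The simulation gives 2.1 in Ptn, 1.0 in Sbt and 56.1% for the grey run.

    Sbt + 2 Ptn → Pdt + Ptn (2.220 M⁻² min⁻¹)
    Pdt → X (0.03144 min⁻¹)
    2 Sbt → E (0.3918 M⁻¹ min⁻¹)

The grey run stands at odds of 1.28 at 7.1 min, which is 2.60 times the violet odds where the rule said 3.00. Two steps act together to hold these odds down: Pdt leaving for X and pairs of Sbt going to E. Take away the step to X and the grey run gives 67.9%, odds of 2.12. Take away the step to E and it gives 66.9%, odds of 2.02. Of the grey charge missing from Pdt, the step to X accounts for 27% and the step to E for 25%.

The earlier runs and the new flask are simulated with constants of no real substance; the scatter is artificial.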